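**Strategy.** The oxolane ring (O1, C2 bearing the 4‑hydroxyphenyl group, C3, C4, C5 bearing the trisubstituted aryl group) is cut at O1–C2 and C3–C4. A chiral (E)‑propenyl p‑tolyl sulfoxide supplies C2–C3 and chloro(methyl)ketene supplies O1–C5–C4. Their Marino‑type lactonisation (sulfoxide O‑acylation, [3,3] shift, closure of the thionium carboxylate) makes both bonds in one operation and transfers chirality from sulfur to C3. The step exploits that C2 and C5 are both benzylic, O‑bearing carbons flanking the cis‑dimethyl pair C3/C4: C2 emerges as an S,O‑acetal and C5 as a lactone carbonyl, so each aryl group is added later and ends trans to its neighbouring methyl.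

Key step: step 2

Assumption (chemistry): the sense of chirality transfer in step 2 is taken from the chair‑like [3,3] model with p‑tolyl pseudo‑equatorial; should the opposite sense be found, the enantiomeric sulfoxide from (1S,2R,5S)‑menthyl (R)‑4‑methylbenzenesulfinate would be carried through the same route.

**Step 1**
Reactants: 1 (1R,2S,5R)-menthyl (S)-4-methylbenzenesulfinate; 2 (E)-1-bromoprop-1-ene
Product: 4 1-methyl-4-[(R)-(1E)-prop-1-ene-1-sulfinyl]benzene, via (E)-prop-1-enylmagnesium bromide 3 (not isolated)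
Conditions: Mg turnings, THF, 35 °C; then 1, toluene/THF, −40 → 0 °C; aq. NH4Cl; chromatography to remove any (Z)-isomer
Reagents that add atoms: none
Why: Andersen sulfoxide synthesis, in which the alkenyl Grignard reagent displaces mentholate at sulfur with inversion, so the (S)-sulfinate should give the (R)-sulfoxide with the (E)-alkene retained.

**Step 2**
Reactants: 4 1-methyl-4-[(R)-(1E)-prop-1-ene-1-sulfinyl]benzene; 5 2,2-dichloropropanoyl chloride
Product: 9 (4R,5R)-3-chloro-3,4-dimethyl-5-[(4-methylphenyl)sulfanyl]oxolan-2-one as a C3 epimer mixture, via chloro(methyl)ketene 6 (not isolated), via oxysulfonium enolate 7 (not isolated), via thionium carboxylate 8 (not isolated)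
Conditions: Zn–Cu couple, Et2O, 35 °C, slow addition of 5; filtration, aq. NaHCO3
Reagents that add atoms: none
Why: Zinc dechlorinates 5 to the ketene 6, which acylates the sulfinyl oxygen of 4 to give enolate 7; its [3,3] sigmatropic shift joins the enolate carbon to the propenyl β‑carbon while S–O breaks, and the carboxylate of thionium ion 8 then closes the lactone by 5‑exo‑trig attack on the thionium carbon, which forms the ring C–O bond. The closest known reaction is the Marino lactonisation of vinyl sulfoxides with dichloroketene (additive‑Pummerer type), run here with the methyl‑bearing chloroketene. The methyl‑bearing carbon from the sulfoxide is set by chirality transfer from sulfur through the chair‑like array with p‑tolyl pseudo‑equatorial, which for the (R,E)-sulfoxide should give the 4R centre; the S,O‑acetal carbon follows by suprafacial collapse (trans to that methyl) and is re‑set in step 4, and the chloro‑methyl carbon forms as an epimer mixture that step 3 converges. The step needs O‑acylation of the sulfoxide to outrun ketene oligomerisation and [2+2] addition, which the high oxygen nucleophilicity of the sulfoxide and its electron‑poor alkene should secure, and it needs geometrically pure (E)-alkene because the (Z)-isomer would lead to the enantiomeric centre.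

**Step 3**
Reactants: 9 (4R,5R)-3-chloro-3,4-dimethyl-5-[(4-methylphenyl)sulfanyl]oxolan-2-one
Product: 10 (3R,4S,5R)-3,4-dimethyl-5-[(4-methylphenyl)sulfanyl]oxolan-2-one
Conditions: (Me3Si)3SiH (1.2 equiv), AIBN (cat.), toluene, 80 °C
Reagents that add atoms: none
Why: Radical‑chain dehalogenation, in which the planar α‑acyl radical should take hydrogen from the bulky silane on the face opposite the adjacent ring methyl, so both epimers of 9 converge on the cis‑dimethyl lactone (3R).

**Step 4**
Reactants: 10 (3R,4S,5R)-3,4-dimethyl-5-[(4-methylphenyl)sulfanyl]oxolan-2-one; 11 benzyl phenyl ether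
Product: 13 (3R,4S,5S)-5-[4-(benzyloxy)phenyl]-3,4-dimethyloxolan-2-one, via acyloxycarbenium ion 12 (not isolated)
Conditions: MeOTf (1.5 equiv), 2,6-di-tert-butyl-4-methylpyridine, 11 (5 equiv), 4 Å MS, CH2Cl2, 0 °C → rt
Reagents that add atoms: none
Why: Friedel–Crafts C‑arylation of a cyclic S,O‑acetal after thiophilic activation (as for thioglycosides): S‑methylation leaves methyl p‑tolyl sulfide as the only possible leaving group, the cyclic cation 12 keeps the ring C–O bond, and the arene should attack through its para position on the face opposite both methyl groups, setting the aryl‑bearing centre (5S) trans to its neighbouring methyl.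

**Step 5**
Reactants: 14 1-(5-bromo-2-hydroxyphenyl)ethan-1-one
Product: 15 1-[2-(benzyloxy)-5-bromophenyl]ethan-1-one
Conditions: BnBr, K2CO3, DMF, rt
Reagents that add atoms: benzyl bromide, BrCc1ccccc1
Why: Williamson ether synthesis on the phenoxide, which protects the phenol for the organometallic and Lewis‑acid steps that follow.

**Step 6**
Reactants: 15 1-[2-(benzyloxy)-5-bromophenyl]ethan-1-one; 16 1-(benzyloxy)-4-(chloromethyl)benzene
Product: 18 rac-2-[2-(benzyloxy)-5-bromophenyl]-1-[4-(benzyloxy)phenyl]propan-2-ol, via benzylic Grignard reagent 17 (not isolated)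
Conditions: Mg turnings, THF, 0 °C, slow addition of 16; then 15, −20 °C → rt; aq. NH4Cl
Reagents that add atoms: none
Why: Grignard addition of the benzylic magnesium reagent to the aryl methyl ketone, which leaves the aryl bromide untouched; the racemic carbinol centre is removed in step 7.

**Step 7**
Reactants: 18 rac-2-[2-(benzyloxy)-5-bromophenyl]-1-[4-(benzyloxy)phenyl]propan-2-ol
Product: 19 1-(benzyloxy)-2-[(1E)-1-[4-(benzyloxy)phenyl]prop-1-en-2-yl]-4-bromobenzene
Conditions: p-TsOH·H2O (5 mol %), toluene, reflux, Dean–Stark; recrystallisation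
Reagents that add atoms: none
Why: Acid‑catalysed E1 dehydration under equilibrating conditions should favour the conjugated trisubstituted (E)-stilbene, which is freed from (Z)- and 1,1‑disubstituted isomers by recrystallisation.

**Step 8**
Reactants: 19 1-(benzyloxy)-2-[(1E)-1-[4-(benzyloxy)phenyl]prop-1-en-2-yl]-4-bromobenzene
Product: 20 1-(benzyloxy)-2-[(2R)-1-[4-(benzyloxy)phenyl]propan-2-yl]-4-bromobenzene
Conditions: H2 (50 bar), [Ir(cod)(L)]BArF (1 mol %; L = (S)-4-tert-butyl-2-[2-(di-o-tolylphosphanyl)phenyl]-4,5-dihydro-1,3-oxazole, BArF = B[3,5-(CF3)2C6H3]4), CH2Cl2, rt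
Reagents that add atoms: none
Why: Iridium–phosphinooxazoline asymmetric hydrogenation of an unfunctionalised (E)-1,2-diarylpropene, in which the ligand controls the alkene face and is chosen as the antipode expected to give the (R)-alkane, while the aryl bromide and benzyl ethers should survive.

**Step 9**
Reactants: 20 1-(benzyloxy)-2-[(2R)-1-[4-(benzyloxy)phenyl]propan-2-yl]-4-bromobenzene; 13 (3R,4S,5S)-5-[4-(benzyloxy)phenyl]-3,4-dimethyloxolan-2-one
Product: 22 (3R,4S,5S)-2-{4-(benzyloxy)-3-[(2R)-1-[4-(benzyloxy)phenyl]propan-2-yl]phenyl}-5-[4-(benzyloxy)phenyl]-3,4-dimethyloxolan-2-ol as an anomer mixture, via aryllithium 21 (not isolated)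
Conditions: n-BuLi (1.05 equiv), THF, −78 °C; then 13, −78 °C; aq. NH4Cl at −78 °C
Reagents that add atoms: none
Why: Bromine–lithium exchange followed by 1,2‑addition of the aryllithium to the lactone, whose cyclic lithium hemiketal should resist a second addition at −78 °C; the cold quench keeps the cis‑dimethyl pair and the anomeric centre is left unset.

**Step 10**
Reactants: 22 (3R,4S,5S)-2-{4-(benzyloxy)-3-[(2R)-1-[4-(benzyloxy)phenyl]propan-2-yl]phenyl}-5-[4-(benzyloxy)phenyl]-3,4-dimethyloxolan-2-ol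
Product: 25 (2S,3S,4R,5R)-2-[4-(benzyloxy)phenyl]-5-{4-(benzyloxy)-3-[(2R)-1-[4-(benzyloxy)phenyl]propan-2-yl]phenyl}-3,4-dimethyloxolane, via oxocarbenium ion 23 (not isolated), via C5-epimeric oxolane 24 (not isolated)
Conditions: Et3SiH (1.3 equiv), BF3·OEt2 (2 equiv), CH2Cl2, −78 °C; then −20 °C until the C5 epimers have converged; aq. NaHCO3
Reagents that add atoms: none
Why: Ionic hydrogenation of the hemiketal through the aryl‑stabilised cyclic oxocarbenium ion, followed by BF3‑mediated equilibration of the benzylic ether carbon by reversible ring opening, which should drive C5 to the thermodynamic 5R configuration with both aryl groups trans to their neighbouring methyls.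

**Step 11**
Reactants: 25 (2S,3S,4R,5R)-2-[4-(benzyloxy)phenyl]-5-{4-(benzyloxy)-3-[(2R)-1-[4-(benzyloxy)phenyl]propan-2-yl]phenyl}-3,4-dimethyloxolane
Product: 26 4-[(2S,3S,4R,5R)-5-{4-hydroxy-3-[(2R)-1-(4-hydroxyphenyl)propan-2-yl]phenyl}-3,4-dimethyloxolan-2-yl]phenol
Conditions: H2 (1 atm), 10% Pd/C, EtOAc, rt, stopped at full debenzylation
Reagents that add atoms: none
Why: Hydrogenolysis of the three aryl benzyl ethers under neutral conditions, which should be faster than cleavage of the ring benzylic C–O bonds and leaves all stereocentres untouched.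

**Compound list**
1 | (1R,2S,5R)-menthyl (S)-4-methylbenzenesulfinate | Cc1ccc(cc1)[S@@](=O)O[C@@H]1C[C@H](C)CC[C@H]1C(C)C | starting material
2 | (E)-1-bromoprop-1-ene | C/C=C/Br | starting material
3 | (E)-prop-1-enylmagnesium bromide | C/C=C/[Mg]Br | intermediate
4 | 1-methyl-4-[(R)-(1E)-prop-1-ene-1-sulfinyl]benzene | C/C=C/[S@@](=O)c1ccc(C)cc1 | intermediate
5 | 2,2-dichloropropanoyl chloride | CC(Cl)(Cl)C(Cl)=O | starting material
6 | chloro(methyl)ketene | CC(Cl)=C=O | intermediate
7 | oxysulfonium enolate (O‑acylated sulfoxide zwitterion) | C/C=C/[S@@+](OC([O-])=C(C)Cl)c1ccc(C)cc1 | intermediate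
8 | thionium carboxylate zwitterion | C[C@H](C=[S+]c1ccc(C)cc1)C(C)(Cl)C(=O)[O-] | intermediate
9 | (4R,5R)-3-chloro-3,4-dimethyl-5-[(4-methylphenyl)sulfanyl]oxolan-2-one (C3 epimer mixture) | CC1(Cl)[C@H](C)[C@@H](Sc2ccc(C)cc2)OC1=O | intermediate
10 | (3R,4S,5R)-3,4-dimethyl-5-[(4-methylphenyl)sulfanyl]oxolan-2-one | C[C@@H]1[C@H](C)[C@@H](Sc2ccc(C)cc2)OC1=O | intermediate
11 | benzyl phenyl ether | C(Oc1ccccc1)c1ccccc1 | starting material
12 | cyclic acyloxycarbenium ion from 10 | C[C@@H]1[C@H](C)C=[O+]C1=O | intermediate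
13 | (3R,4S,5S)-5-[4-(benzyloxy)phenyl]-3,4-dimethyloxolan-2-one | C[C@@H]1[C@H](C)[C@@H](c2ccc(OCc3ccccc3)cc2)OC1=O | intermediate
14 | 1-(5-bromo-2-hydroxyphenyl)ethan-1-one | CC(=O)c1cc(Br)ccc1O | starting material
15 | 1-[2-(benzyloxy)-5-bromophenyl]ethan-1-one | CC(=O)c1cc(Br)ccc1OCc1ccccc1 | intermediate
16 | 1-(benzyloxy)-4-(chloromethyl)benzene | ClCc1ccc(OCc2ccccc2)cc1 | starting material
17 | [4-(benzyloxy)benzyl]magnesium chloride | Cl[Mg]Cc1ccc(OCc2ccccc2)cc1 | intermediate
18 | rac-2-[2-(benzyloxy)-5-bromophenyl]-1-[4-(benzyloxy)phenyl]propan-2-ol | CC(O)(Cc1ccc(OCc2ccccc2)cc1)c1cc(Br)ccc1OCc1ccccc1 | intermediate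
19 | 1-(benzyloxy)-2-[(1E)-1-[4-(benzyloxy)phenyl]prop-1-en-2-yl]-4-bromobenzene | C/C(=C\c1ccc(OCc2ccccc2)cc1)c1cc(Br)ccc1OCc1ccccc1 | intermediate
20 | 1-(benzyloxy)-2-[(2R)-1-[4-(benzyloxy)phenyl]propan-2-yl]-4-bromobenzene | Brc1ccc(OCc2ccccc2)c([C@H](C)Cc2ccc(OCc3ccccc3)cc2)c1 | intermediate
21 | {4-(benzyloxy)-3-[(2R)-1-[4-(benzyloxy)phenyl]propan-2-yl]phenyl}lithium | [Li]c1ccc(OCc2ccccc2)c([C@H](C)Cc2ccc(OCc3ccccc3)cc2)c1 | intermediate
22 | (3R,4S,5S)-2-{4-(benzyloxy)-3-[(2R)-1-[4-(benzyloxy)phenyl]propan-2-yl]phenyl}-5-[4-(benzyloxy)phenyl]-3,4-dimethyloxolan-2-ol (anomer mixture) | C[C@@H]1[C@H](C)[C@@H](c2ccc(OCc3ccccc3)cc2)OC1(O)c1ccc(OCc2ccccc2)c([C@H](C)Cc2ccc(OCc3ccccc3)cc2)c1 | intermediate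
23 | cyclic 2-aryl oxocarbenium ion from 22 | C[C@@H]1[C@H](C)[C@@H](c2ccc(OCc3ccccc3)cc2)[O+]=C1c1ccc(OCc2ccccc2)c([C@H](C)Cc2ccc(OCc3ccccc3)cc2)c1 | intermediate
24 | (2S,3S,4R,5S)-2-[4-(benzyloxy)phenyl]-5-{4-(benzyloxy)-3-[(2R)-1-[4-(benzyloxy)phenyl]propan-2-yl]phenyl}-3,4-dimethyloxolane (C5 epimer) | C[C@@H]1[C@H](C)[C@@H](c2ccc(OCc3ccccc3)cc2)O[C@@H]1c1ccc(OCc2ccccc2)c([C@H](C)Cc2ccc(OCc3ccccc3)cc2)c1 | intermediate
25 | (2S,3S,4R,5R)-2-[4-(benzyloxy)phenyl]-5-{4-(benzyloxy)-3-[(2R)-1-[4-(benzyloxy)phenyl]propan-2-yl]phenyl}-3,4-dimethyloxolane | C[C@@H]1[C@H](C)[C@@H](c2ccc(OCc3ccccc3)cc2)O[C@H]1c1ccc(OCc2ccccc2)c([C@H](C)Cc2ccc(OCc3ccccc3)cc2)c1 | intermediate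
26 | 4-[(2S,3S,4R,5R)-5-{4-hydroxy-3-[(2R)-1-(4-hydroxyphenyl)propan-2-yl]phenyl}-3,4-dimethyloxolan-2-yl]phenol | C[C@@H]1[C@H](C)[C@@H](c2ccc(O)cc2)O[C@H]1c1ccc(O)c([C@H](C)Cc2ccc(O)cc2)c1 | target

**Count.** Total: 11 steps. Longest linear sequence: 7 steps (steps 1–4, 9–11); the arene branch (steps 5–8, then 9–11) is equally long.

**Steps most likely to fail**

Step 2. O‑acylation of the sulfoxide by the less electrophilic alkylchloroketene may be outrun by ketene oligomerisation, and chirality transfer from an (E)-sulfoxide may be incomplete. The fallback sets out from 4 and uses the documented partner, dichloroketene F1 (trichloroacetyl chloride, Zn–Cu couple, Et2O), to give (4R,5R)-3,3-dichloro-4-methyl-5-[(4-methylphenyl)sulfanyl]oxolan-2-one F2. Zn in AcOH removes both chlorines to give (4S,5R)-4-methyl-5-[(4-methylphenyl)sulfanyl]oxolan-2-one F3. LDA then MeI should give the trans‑dimethyl lactone (3S,4S,5R)-3,4-dimethyl-5-[(4-methylphenyl)sulfanyl]oxolan-2-one F4. Deprotonation (LiHMDS, −78 °C) and kinetic protonation with 2,6-di-tert-butylphenol on the face opposite the ring methyl should then give the cis‑dimethyl lactone, and the route is rejoined at 10.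

Step 4. Ionisation of the S‑methylated acetal to the destabilised acyloxycarbenium ion may be slow, and the arene may attack ortho or not at all. The fallback sets out from 10: m‑CPBA oxidation gives the sulfone (3R,4S,5R)-3,4-dimethyl-5-(4-methylbenzenesulfonyl)oxolan-2-one F5, from which only sulfinate can leave. Lewis‑acid‑assisted displacement of this 2‑sulfonyl cyclic ether with bis[4-(benzyloxy)phenyl]zinc F6 (from commercial 4-(benzyloxy)phenylmagnesium bromide and ZnBr2, THF) should deliver the aryl group trans to the methyl, and the route is rejoined at 13.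

Step 10. The cis‑dimethyl relationship may be lost by enol‑ether formation from the aryl oxocarbenium ion, and the benzylic ethers may be opened reductively while silane and BF3 are present during equilibration. The fallback sets out from 13 and avoids a hydride step. DIBAL‑H (CH2Cl2, −78 °C) gives the lactol (3R,4S,5S)-5-[4-(benzyloxy)phenyl]-3,4-dimethyloxolan-2-ol F7. BF3·OEt2‑promoted Friedel–Crafts arylation then uses the arene 1-(benzyloxy)-2-[(2R)-1-[4-(benzyloxy)phenyl]propan-2-yl]benzene F8 (from 20 by n‑BuLi, then MeOH); the arene should enter para to its benzyloxy group and trans to the neighbouring methyl. This bypasses steps 9 and 10 and rejoins the route at 25.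

**Further compounds**
F1 | step 2 | dichloroketene | ClC(Cl)=C=O
F2 | step 2 | (4R,5R)-3,3-dichloro-4-methyl-5-[(4-methylphenyl)sulfanyl]oxolan-2-one | ClC1(Cl)[C@H](C)[C@@H](Sc2ccc(C)cc2)OC1=O
F3 | step 2 | (4S,5R)-4-methyl-5-[(4-methylphenyl)sulfanyl]oxolan-2-one | O=C1C[C@H](C)[C@@H](Sc2ccc(C)cc2)O1
F4 | step 2 | (3S,4S,5R)-3,4-dimethyl-5-[(4-methylphenyl)sulfanyl]oxolan-2-one | C[C@H]1[C@H](C)[C@@H](Sc2ccc(C)cc2)OC1=O
F5 | step 4 | (3R,4S,5R)-3,4-dimethyl-5-(4-methylbenzenesulfonyl)oxolan-2-one | C[C@@H]1[C@H](C)[C@@H](S(=O)(=O)c2ccc(C)cc2)OC1=O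
F6 | step 4 | bis[4-(benzyloxy)phenyl]zinc | C(Oc1ccc([Zn]c2ccc(OCc3ccccc3)cc2)cc1)c1ccccc1
F7 | step 10 | (3R,4S,5S)-5-[4-(benzyloxy)phenyl]-3,4-dimethyloxolan-2-ol | C[C@@H]1[C@H](C)[C@@H](c2ccc(OCc3ccccc3)cc2)OC1O
F8 | step 10 | 1-(benzyloxy)-2-[(2R)-1-[4-(benzyloxy)phenyl]propan-2-yl]benzene | C[C@H](Cc1ccc(OCc2ccccc2)cc1)c1ccccc1OCc1ccccc1
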